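A small charge of initiator, 1.4 mM, is set against 0.27 M of solid substrate that enters solution slowly, and the chain it starts has to turn that solid substrate into product.

solid substrate 0.27 M; reagent 0.297 M; initiator 1.4 mM; time 30 h

* amount of product at 30 h, in percent of the solid substrate charged
* concentration of starting material in solution at 30 h, in percent of saturation

    solid substrate ⇌ starting material, rate k1*(cs1 - [starting material]) while solid is left; crystals form when [starting material] > cs1 (cs1 = 0.22 M, k1 = 1.7 × 10⁻⁶ s⁻¹)
    starting material + initiating radical → chain carrier (k2 = 390 M⁻¹ s⁻¹)
    2 chain carrier → ended chains (k3 = 1.6 × 10⁸ M⁻¹ s⁻¹)
    initiator → 2 initiating radical (k4 = 8.9 × 10⁻⁶ s⁻¹)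
    reagent + chain carrier → product + initiating radical (k5 = 1300 M⁻¹ s⁻¹)

- a species is counted by the solid substrate in it: one ended chains counts as two
- where a step has two of a species, its rate is k times that concentration squared, and two are used at each turn
- given per volume of solution although it is solid: solid substrate
- at the start none of the solid substrate is in solution
- starting material means what is dissolved; the solid is not counted in it
- run time (flask): 30 h

Which charge do you balance? In this flask the solid substrate, because its 0.27 M stands below the 0.297 M of reagent, so it is the limiting reagent. What has dissolved equals c(starting material) plus c(chain carrier) plus c(product) plus c(ended chains), each ended chain counted as two.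

How much can have dissolved by 30 h? Into a solution kept empty, the inflow is the coefficient times the solubility, and this inflow times the time comes to 0.0404 M, the dissolution ceiling. That is 15.0% of the charge, so solid remains.

But does the solution stay empty? A dissolved molecule waits for an initiating radical. The initiator has given about 1.73 mM of them by then, and the step of reagent with chain carrier hands one back for each chain carrier it uses. The wait is therefore 1.48 s, against 163 h for the inflow to fill the solution. So c(starting material) sits at inflow times wait, <0.001% of saturation.

And early, with fewer radicals? At 3.00 h I reckon a wait of 9.99 s, still far shorter.

Does the chain leak? At this inflow c(chain carrier) is 9.69 × 10⁻¹⁰ M, and termination takes a share of 0.0803% of the carriers. I commit to about 15.0%.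

The forecast gave 14.95% of product, within 14.7% to 15.1%, and <0.001% of saturation, holding that “dissolution limits the rate and starting material stays near zero”.

The simulation of the flask gives 14.9% of product and 0% of saturation.

The ceiling of 0.0404 M is reckoned from the coefficient, the solubility and the time, with no solid charge in it, so for the neighbouring flask with 1.1 M of solid substrate the same reckoning divides the same 0.0404 M by the larger charge and expects 3.67%. There the reagent is the smaller charge, yet the ceiling stands below it. The simulation of that neighbouring flask gives 3.67%, with 96% of its solid substrate and 86% of its reagent still there at 30.0 h.

Its constants were chosen freely.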